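**Strategy.** The pyranone is cut at O1–C2 and C3–C4. This exposes the unit O1–C8a=C4a–C4=O as an α-oxoketene whose ketene carbon C4 sits outside the carbocycle C4a/C5/C6/C7/C8/C8a. The key step makes this ketene by thermal Wolff rearrangement of a fully functionalised 2-diazocycloheptane-1,3-dione built from D-ribonolactone: loss of N2 pushes C4 out of the seven-membered ring, which contracts to the cyclohexene ring with the three oxygens and the chlorine already in place, and a 2-methoxy-1-alkene traps the ketene in a [4+2] that builds the pyranone in the same flask. One acid treatment then frees the target.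

Key step: step 9

Locants in the seven-membered intermediates follow cycloheptane-1,3-dione numbering (C1 and C3 carbonyls, C2 between them, C4/C5 the dioxolane carbons, C6 the carbinol, C7 the methylene or chloromethine).

**Step 1**
Reactants: 1 2,3-O-isopropylidene-D-ribono-1,4-lactone
Product: 2 2,3-O-isopropylidene-L-erythruronolactone (lactol form; anomeric mixture)
Conditions: NaOH (1.0 equiv), H2O, 40 °C; NaIO4, 0 °C to rt; HCl to pH 3
Reagents that add atoms: sodium hydroxide, [Na+].[OH-]
Why: Saponification frees the C4,C5-diol, periodate glycol cleavage (Malaprade) removes C5 as formaldehyde and the aldehydo-acid closes on acidification to the pseudo-acid lactol, the two dioxolane stereocentres (ribose C2/C3) being untouched.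

**Step 2**
Reactants: 2 2,3-O-isopropylidene-L-erythruronolactone; 3 1-(triphenyl-λ5-phosphanylidene)propan-2-one
Product: 5 (3aR,6R,6aR)-2,2-dimethyl-6-(2-oxopropyl)dihydrofuro[3,4-d][1,3]dioxol-4(3aH)-one, via enone acid 4 (not isolated)
Conditions: 3 (1.3 equiv), PhMe, 80 °C; then DBU (10 mol %), rt
Reagents that add atoms: none
Why: Wittig olefination of the ring-opened aldehydo-acid should give enone acid 4, which lactonises by reversible 5-exo oxa-Michael addition (the Wittig/oxa-Michael cascade known for 2-formylbenzoic acid to phthalides), and under this equilibration the acetonyl group takes the convex face trans to the dioxolane, which sets the new centre in the D-ribo (6R) sense.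

**Step 3**
Reactants: 5 (3aR,6R,6aR)-2,2-dimethyl-6-(2-oxopropyl)dihydrofuro[3,4-d][1,3]dioxol-4(3aH)-one
Product: 6 (4R,5R,6R)-6-hydroxy-4,5-(isopropylidenedioxy)cycloheptane-1,3-dione
Conditions: LDA (2.2 equiv), THF, −78 to −20 °C; AcOH quench
Reagents that add atoms: none
Why: Intramolecular Claisen (Dieckmann-type) transacylation, in which the kinetic methyl-ketone enolate attacks the lactone carbonyl through a six-membered transition state and the bridged hemiketal alkoxide collapses by expelling the C6 alkoxide, should give the seven-membered 1,3-dione as its stabilised dianion without touching a stereocentre.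

**Step 4**
Reactants: 6 (4R,5R,6R)-6-hydroxy-4,5-(isopropylidenedioxy)cycloheptane-1,3-dione
Product: 7 (4R,5R,6R)-2-diazo-6-hydroxy-4,5-(isopropylidenedioxy)cycloheptane-1,3-dione
Conditions: p-ABSA, Et3N, MeCN, 0 °C to rt
Reagents that add atoms: 4-acetamidobenzenesulfonyl azide, CC(=O)Nc1ccc(cc1)S(=O)(=O)N=[N+]=[N-]
Why: Regitz diazo transfer to the acidic C2 of the 1,3-dione tolerates the free hydroxyl and creates no stereocentre.

**Step 5**
Reactants: 7 (4R,5R,6R)-2-diazo-6-hydroxy-4,5-(isopropylidenedioxy)cycloheptane-1,3-dione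
Product: 9 (4R,5S,6S,7R)-6-(tert-butyldimethylsilyloxy)-7-chloro-2-diazo-4,5-(isopropylidenedioxy)cycloheptane-1,3-dione, via enoldiazo bis-silyl ether 8 (not isolated)
Conditions: TBSOTf (2.5 equiv), Et3N, CH2Cl2, −78 to 0 °C; pentane, filter, concentrate; NCS (1.05 equiv), THF, −78 to 0 °C
Reagents that add atoms: tert-butyldimethylsilyl triflate, CC(C)(C)[Si](C)(C)OS(=O)(=O)C(F)(F)F; N-chlorosuccinimide, ClN1C(=O)CCC1=O
Why: TBSOTf/Et3N silylates the C6 hydroxyl and soft-enolises the C1 ketone toward its only methylene (C7) to give enoldiazo silyl ether 8, and NCS then chlorinates this silyl enol ether at C7 (α-halogenation of a silyl enol ether) from the face opposite the three cis oxygen substituents, so that chlorine should end up trans to the C6 silyloxy group (7R).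

**Step 6**
Reactants: 10 3-(3-hydroxy-4-methoxyphenyl)propanoic acid
Product: 11 methyl 3-(3-hydroxy-4-methoxyphenyl)propanoate
Conditions: MeOH, H2SO4 (cat.), reflux
Reagents that add atoms: methanol, CO
Why: Fischer esterification converts the acid only, the phenol being inert under these conditions.

**Step 7**
Reactants: 11 methyl 3-(3-hydroxy-4-methoxyphenyl)propanoate
Product: 12 methyl 3-[4-methoxy-3-(methoxymethoxy)phenyl]propanoate
Conditions: MOMCl, iPr2NEt, CH2Cl2, 0 °C to rt
Reagents that add atoms: chloromethyl methyl ether, COCCl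
Why: O-Alkylation of the phenol (Williamson type) gives an acetal that survives titanium methylenation and heat, masks the phenol against the ketene of step 9 and is removed by the final acid.

**Step 8**
Reactants: 12 methyl 3-[4-methoxy-3-(methoxymethoxy)phenyl]propanoate
Product: 13 2-methoxy-4-[4-methoxy-3-(methoxymethoxy)phenyl]but-1-ene
Conditions: Cp2TiMe2 (2.5 equiv), PhMe, 65 °C, dark
Reagents that add atoms: dimethyltitanocene, C[Ti](C)(C1C=CC=C1)C1C=CC=C1
Why: Petasis methylenation of the ester carbonyl through Cp2Ti=CH2 and an oxatitanacyclobutane gives the 2-methoxy-1-alkene regiospecifically, with no isomerisation to the internal enol ether.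

**Step 9**
Reactants: 9 (4R,5S,6S,7R)-6-(tert-butyldimethylsilyloxy)-7-chloro-2-diazo-4,5-(isopropylidenedioxy)cycloheptane-1,3-dione; 13 2-methoxy-4-[4-methoxy-3-(methoxymethoxy)phenyl]but-1-ene
Product: 16 (5S,6S,7S,8R)-7-(tert-butyldimethylsilyloxy)-8-chloro-5,6-(isopropylidenedioxy)-2-{2-[4-methoxy-3-(methoxymethoxy)phenyl]ethyl}-5,6,7,8-tetrahydro-4H-chromen-4-one, via α-oxoketene 14 (not isolated), via 2-methoxy-dihydropyranone cycloadduct 15 (not isolated)
Conditions: 13 (3 equiv), PhMe, 140 °C (sealed tube, μW), 15 min; then CSA (10 mol %), rt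
Reagents that add atoms: none
Why: Thermolysis of the s-Z,s-Z-locked cyclic 2-diazo-1,3-dione extrudes N2 in a concerted Wolff rearrangement in which C4 migrates from the C3 carbonyl to the diazo carbon, so the seven-membered ring contracts by this 1,2-shift to the six-membered 2-oxocyclohexylidene ketene 14 and C3 leaves the ring to become C4 of the chromone. The closest known reaction type is the ring-contractive Wolff rearrangement of cyclic 2-diazo-1,3-diketones with in situ hetero-Diels–Alder capture of the α-oxoketene by enol ethers. The pyranone ring closes by an intermolecular [4+2] of the 1-oxadiene O=C8a–C4a=C4 with the enol ether, whose nucleophilic CH2 terminus bonds to the ketene carbon and whose alkoxy carbon bonds to the ketone oxygen, and acid then eliminates methanol from the C2 ketal of 15 to give the 4-pyranone. No lasting stereocentre is created: the migrating methine moves with retention of configuration and becomes C5, the centres that become C6, C7 and C8 are spectators, and the transient ketal centre at C2 is erased. The step needs migration of the dioxolane methine C4 and not of the chloromethine C7, which should be secured by the σ-withdrawing, non-donating chlorine that lowers the migratory aptitude of C7 (as for α-halo- and perfluoroalkyl groups in Wolff and Baeyer–Villiger shifts), whereas the α-oxygen on C4 supports the shift by lone-pair donation. Concerted N2 loss avoids a free carbene, so the electron-rich enol ether should not be cyclopropanated, and its excess outruns ketene dimerisation.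

**Step 10**
Reactants: 16 (5S,6S,7S,8R)-7-(tert-butyldimethylsilyloxy)-8-chloro-5,6-(isopropylidenedioxy)-2-{2-[4-methoxy-3-(methoxymethoxy)phenyl]ethyl}-5,6,7,8-tetrahydro-4H-chromen-4-one
Product: 17 (5S,6S,7S,8R)-8-chloro-5,6,7-trihydroxy-2-[2-(3-hydroxy-4-methoxyphenyl)ethyl]-5,6,7,8-tetrahydro-4H-chromen-4-one
Conditions: TFA/H2O (9:1), 0 °C to rt
Reagents that add atoms: none
Why: Acid hydrolysis cleaves the acetonide, the silyl ether and the aryl MOM acetal in one operation, while the secondary chloride at C8 next to the protonated, electron-poor pyranone should not ionise, so all four stereocentres are retained.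

**Compound list**

1 | 2,3-O-isopropylidene-D-ribono-1,4-lactone, (3aR,6R,6aR)-6-(hydroxymethyl)-2,2-dimethyldihydrofuro[3,4-d][1,3]dioxol-4(3aH)-one | OC[C@H]1OC(=O)[C@@H]2OC(C)(C)O[C@H]12 | starting material
2 | 2,3-O-isopropylidene-L-erythruronolactone, (3aR,6aS)-6-hydroxy-2,2-dimethyldihydrofuro[3,4-d][1,3]dioxol-4(3aH)-one, anomeric mixture | OC1OC(=O)[C@@H]2OC(C)(C)O[C@H]12 | intermediate
3 | 1-(triphenyl-λ5-phosphanylidene)propan-2-one (acetonylidenetriphenylphosphorane) | CC(=O)C=P(c1ccccc1)(c1ccccc1)c1ccccc1 | starting material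
4 | (4R,5R)-2,2-dimethyl-5-[(E)-3-oxobut-1-enyl]-1,3-dioxolane-4-carboxylic acid (cis-dioxolane) | CC(=O)/C=C/[C@H]1OC(C)(C)O[C@H]1C(=O)O | intermediate (not isolated)
5 | (3aR,6R,6aR)-2,2-dimethyl-6-(2-oxopropyl)dihydrofuro[3,4-d][1,3]dioxol-4(3aH)-one (acetonyl trans to the dioxolane) | CC(=O)C[C@H]1OC(=O)[C@@H]2OC(C)(C)O[C@H]12 | intermediate
6 | (4R,5R,6R)-6-hydroxy-4,5-(isopropylidenedioxy)cycloheptane-1,3-dione (three oxygens all cis) | O=C1C[C@@H](O)[C@H]2OC(C)(C)O[C@H]2C(=O)C1 | intermediate
7 | (4R,5R,6R)-2-diazo-6-hydroxy-4,5-(isopropylidenedioxy)cycloheptane-1,3-dione | [N-]=[N+]=C1C(=O)C[C@@H](O)[C@H]2OC(C)(C)O[C@H]2C1=O | intermediate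
8 | (5R,6S,7R)-3,5-bis(tert-butyldimethylsilyloxy)-2-diazo-6,7-(isopropylidenedioxy)cyclohept-3-en-1-one (C1=C7 enol silyl ether of the O-silylated diazodione) | [N-]=[N+]=C1C(O[Si](C)(C)C(C)(C)C)=C[C@@H](O[Si](C)(C)C(C)(C)C)[C@H]2OC(C)(C)O[C@H]2C1=O | intermediate (not isolated)
9 | (4R,5S,6S,7R)-6-(tert-butyldimethylsilyloxy)-7-chloro-2-diazo-4,5-(isopropylidenedioxy)cycloheptane-1,3-dione (Cl trans to the three cis oxygens) | [N-]=[N+]=C1C(=O)[C@H](Cl)[C@@H](O[Si](C)(C)C(C)(C)C)[C@H]2OC(C)(C)O[C@H]2C1=O | intermediate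
10 | 3-(3-hydroxy-4-methoxyphenyl)propanoic acid (dihydroisoferulic acid) | OC(=O)CCc1ccc(OC)c(O)c1 | starting material
11 | methyl 3-(3-hydroxy-4-methoxyphenyl)propanoate | COC(=O)CCc1ccc(OC)c(O)c1 | intermediate
12 | methyl 3-[4-methoxy-3-(methoxymethoxy)phenyl]propanoate | COCOc1cc(CCC(=O)OC)ccc1OC | intermediate
13 | 2-methoxy-4-[4-methoxy-3-(methoxymethoxy)phenyl]but-1-ene | COCOc1cc(CCC(=C)OC)ccc1OC | intermediate
14 | (3S,4S,5S,6R)-5-(tert-butyldimethylsilyloxy)-6-chloro-3,4-(isopropylidenedioxy)-2-(oxomethylidene)cyclohexan-1-one (α-oxoketene) | O=C=C1C(=O)[C@H](Cl)[C@@H](O[Si](C)(C)C(C)(C)C)[C@H]2OC(C)(C)O[C@@H]12 | intermediate (not isolated)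
15 | (5S,6S,7S,8R)-7-(tert-butyldimethylsilyloxy)-8-chloro-5,6-(isopropylidenedioxy)-2-methoxy-2-{2-[4-methoxy-3-(methoxymethoxy)phenyl]ethyl}-2,3,5,6,7,8-hexahydro-4H-chromen-4-one (C2 epimers) | COCOc1cc(CCC2(OC)CC(=O)C3=C(O2)[C@H](Cl)[C@@H](O[Si](C)(C)C(C)(C)C)[C@H]2OC(C)(C)O[C@@H]32)ccc1OC | intermediate (not isolated)
16 | (5S,6S,7S,8R)-7-(tert-butyldimethylsilyloxy)-8-chloro-5,6-(isopropylidenedioxy)-2-{2-[4-methoxy-3-(methoxymethoxy)phenyl]ethyl}-5,6,7,8-tetrahydro-4H-chromen-4-one | COCOc1cc(CCc2cc(=O)c3c(o2)[C@H](Cl)[C@@H](O[Si](C)(C)C(C)(C)C)[C@H]2OC(C)(C)O[C@@H]32)ccc1OC | intermediate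
17 | (5S,6S,7S,8R)-8-chloro-5,6,7-trihydroxy-2-[2-(3-hydroxy-4-methoxyphenyl)ethyl]-5,6,7,8-tetrahydro-4H-chromen-4-one | COc1ccc(CCc2cc(=O)c3c(o2)[C@H](Cl)[C@@H](O)[C@@H](O)[C@H]3O)cc1O | target

**Step count.** Total: 10 steps. Longest linear sequence: 7 steps (1, 2, 3, 4, 5, 9, 10).

**Steps most likely to fail**

1. Step 9 (key step). What may go wrong: the chloromethine C7 migrates in competition with C4 and gives the regioisomeric ketene; HCl or silanol is lost from the α-chloro-β-silyloxy ketone at 140 °C before N2 leaves; or the ketene dimerises faster than it is trapped. The fallback separates nitrogen loss from the cycloaddition. It sets out from 9, which is photolysed (λ > 300 nm) in acetone at 0 °C, so that the Wolff contraction runs without heat and the solvent captures the α-oxoketene as (5S,6S,7S,8R)-7-(tert-butyldimethylsilyloxy)-8-chloro-5,6-(isopropylidenedioxy)-2,2-dimethyl-5,6,7,8-tetrahydro-4H-benzo[d][1,3]dioxin-4-one F1. This dioxinone can be purified, so a regioisomer from C7 migration would be removed before the enol ether is committed. Heating F1 with 13 in toluene at 110 °C should release 14 slowly by retro-[4+2] loss of acetone, and cycloaddition followed by CSA brings the route back at 16.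

2. Step 3. What may go wrong: the methyl enolate equilibrates to the C7 enolate, which expels the lactone carboxylate by E1cB (retro-oxa-Michael), or the lactone α-position is deprotonated. The fallback replaces the lactone by an open-chain acyl donor with a poor β-leaving group. It sets out from 5, which is opened under non-basic conditions (Me3Al, MeNHOMe·HCl, CH2Cl2, 0 °C) to (4R,5R)-5-[(1R)-1-hydroxy-3-oxobutyl]-N-methoxy-N,2,2-trimethyl-1,3-dioxolane-4-carboxamide F2. Silylation (TBSOTf, 2,6-lutidine) gives (4R,5S)-5-[(1R)-1-(tert-butyldimethylsilyloxy)-3-oxobutyl]-N-methoxy-N,2,2-trimethyl-1,3-dioxolane-4-carboxamide F3. Kinetic enolisation of the methyl ketone (LDA, −78 °C) and intramolecular acylation by the Weinreb amide should give (4R,5S,6R)-6-(tert-butyldimethylsilyloxy)-4,5-(isopropylidenedioxy)cycloheptane-1,3-dione F4. Diazo transfer (p-ABSA, Et3N) gives (4R,5S,6R)-6-(tert-butyldimethylsilyloxy)-2-diazo-4,5-(isopropylidenedioxy)cycloheptane-1,3-dione F5, and TBSOTf/Et3N converts F5 into the enol silyl ether, where the route is rejoined at 8.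

3. Step 5. What may go wrong: poor facial selectivity in the chlorination of the flexible seven-membered enol ether, or attack of electrophilic chlorine at the diazo carbon. The fallback changes from kinetic electrophilic chlorination to bromination followed by thermodynamic halide exchange. It sets out from 8, which is brominated with the more reactive NBS at −78 °C to (4R,5S,6S)-7-bromo-6-(tert-butyldimethylsilyloxy)-2-diazo-4,5-(isopropylidenedioxy)cycloheptane-1,3-dione F6 (either C7 epimer). LiCl in DMF then displaces bromide by SN2 at the activated α-keto carbon; continued invertive chloride exchange on the α-chloro ketone should funnel both epimers to the chloride with chlorine anti to the neighbouring silyloxy group, expected to be the more stable one, and the route is rejoined at 9.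

**Further compounds**

F1 | step 9 | (5S,6S,7S,8R)-7-(tert-butyldimethylsilyloxy)-8-chloro-5,6-(isopropylidenedioxy)-2,2-dimethyl-5,6,7,8-tetrahydro-4H-benzo[d][1,3]dioxin-4-one | CC1(C)OC(=O)C2=C(O1)[C@H](Cl)[C@@H](O[Si](C)(C)C(C)(C)C)[C@H]1OC(C)(C)O[C@@H]21
F2 | step 3 | (4R,5R)-5-[(1R)-1-hydroxy-3-oxobutyl]-N-methoxy-N,2,2-trimethyl-1,3-dioxolane-4-carboxamide | CC(=O)C[C@@H](O)[C@H]1OC(C)(C)O[C@H]1C(=O)N(C)OC
F3 | step 3 | (4R,5S)-5-[(1R)-1-(tert-butyldimethylsilyloxy)-3-oxobutyl]-N-methoxy-N,2,2-trimethyl-1,3-dioxolane-4-carboxamide | CC(=O)C[C@@H](O[Si](C)(C)C(C)(C)C)[C@H]1OC(C)(C)O[C@H]1C(=O)N(C)OC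
F4 | step 3 | (4R,5S,6R)-6-(tert-butyldimethylsilyloxy)-4,5-(isopropylidenedioxy)cycloheptane-1,3-dione | O=C1C[C@@H](O[Si](C)(C)C(C)(C)C)[C@H]2OC(C)(C)O[C@H]2C(=O)C1
F5 | step 3 | (4R,5S,6R)-6-(tert-butyldimethylsilyloxy)-2-diazo-4,5-(isopropylidenedioxy)cycloheptane-1,3-dione | [N-]=[N+]=C1C(=O)C[C@@H](O[Si](C)(C)C(C)(C)C)[C@H]2OC(C)(C)O[C@H]2C1=O
F6 | step 5 | (4R,5S,6S)-7-bromo-6-(tert-butyldimethylsilyloxy)-2-diazo-4,5-(isopropylidenedioxy)cycloheptane-1,3-dione (C7 epimers) | [N-]=[N+]=C1C(=O)C(Br)[C@@H](O[Si](C)(C)C(C)(C)C)[C@H]2OC(C)(C)O[C@H]2C1=O
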